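**Plan**
- Retrosynthesis: the lactone bond O2–C1 and the C3–C4 bond are cut first (enol lactonisation; acylation of the C4 carbanion of an ortho-toluate by a hexanoyl unit). Ring A is then cut at C7–C8 and C4a–C8a, and last the alkynyl C–O bond to ring B.
- Enabling feature: in ring A of the isocoumarin (C4a, C5, C6, C7, C8, C8a), the pair C8(OAr)–C8a(C1=O) is the C≡C of a 3-aryloxypropiolate, and C7–C6(O)–C5–C4a(–C4H3) is a 2-silyloxypenta-1,3-diene. Ring A is therefore a Diels–Alder adduct two hydrogens below the arene.
- Forward order: ring B is bought as olivetol and converted into its C1' phenol, then into the aryloxypropiolate. Ring A arises by cycloaddition and DDQ dehydrogenation. The pyranone ring closes last, followed by debenzylation.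
- Stereochemistry: the target has no stereocentre. The single sp3 centre of the cycloadduct forms racemic and is erased on aromatisation; the diene E geometry comes from (E)-pent-3-en-2-one.

Key step: step 8

Remark: the diene carries a tert-butyldimethylsilyl group instead of trimethylsilyl so that the cycloadduct and the arene derived from it can be isolated. Commercial (E)-pent-3-en-2-one is assumed to be distilled free of its isomers before use.

**Route**

Step 1
Reactants: 1 olivetol
Product: 3 2,4-dihydroxy-6-pentylbenzaldehyde, via aryl iminium salt 2 (not isolated)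
Conditions: POCl3, DMF, 0 °C to rt; then H2O, 50 °C
Reagents that add atoms: N,N-dimethylformamide CN(C)C=O; water O
Why: Vilsmeier–Haack formylation of a 5-alkylresorcinol is expected at the ring position para to one hydroxyl and ortho to the other, next to the pentyl chain, as known for orcinol-type substrates.

Step 2
Reactants: 3 2,4-dihydroxy-6-pentylbenzaldehyde
Product: 4 2-hydroxy-4-methoxy-6-pentylbenzaldehyde
Conditions: MeI (1.05 equiv), K2CO3 (1.0 equiv), acetone, rt
Reagents that add atoms: iodomethane CI
Why: Williamson etherification should occur at the 4-hydroxyl, which is the more acidic one and is not tied up in the hydrogen bond to the formyl group.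

Step 3
Reactants: 4 2-hydroxy-4-methoxy-6-pentylbenzaldehyde
Product: 5 2-(benzyloxy)-4-methoxy-6-pentylbenzaldehyde
Conditions: BnBr, K2CO3, DMF, 60 °C
Reagents that add atoms: benzyl bromide BrCc1ccccc1
Why: Williamson benzylation of the remaining chelated phenol proceeds under slightly more forcing conditions in a dipolar aprotic solvent.

Step 4
Reactants: 5 2-(benzyloxy)-4-methoxy-6-pentylbenzaldehyde
Product: 7 2-(benzyloxy)-4-methoxy-6-pentylphenol, via aryl formate 6 (not isolated)
Conditions: mCPBA, CH2Cl2, 0 °C to rt; aq. NaHCO3 wash; then K2CO3 (0.2 equiv), MeOH, rt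
Reagents that add atoms: 3-chloroperoxybenzoic acid OOC(=O)c1cccc(Cl)c1
Why: Baeyer–Villiger (Dakin-type) oxidation of an ortho,para-dialkoxybenzaldehyde proceeds with migration of the electron-rich aryl group, and the resulting formate is cleaved by methanolysis.

Step 5
Reactants: 7 2-(benzyloxy)-4-methoxy-6-pentylphenol, 8 trichloroethylene
Product: 9 1-(benzyloxy)-2-{[(E)-1,2-dichloroethenyl]oxy}-5-methoxy-3-pentylbenzene
Conditions: K2CO3, DMF, 70 °C
Reagents that add atoms: none
Why: The base converts trichloroethylene into dichloroacetylene, to which the phenoxide adds in anti fashion; this is the known synthesis of aryl (E)-1,2-dichlorovinyl ethers from phenols.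

Step 6
Reactants: 9 1-(benzyloxy)-2-{[(E)-1,2-dichloroethenyl]oxy}-5-methoxy-3-pentylbenzene, 10 methyl chloroformate
Product: 13 methyl 3-[2-(benzyloxy)-4-methoxy-6-pentylphenoxy]prop-2-ynoate, via aryl chloroethynyl ether 11 (not isolated), via lithium aryloxyacetylide 12 (not isolated)
Conditions: n-BuLi (2.2 equiv), THF, −78 to −40 °C; then ClCO2Me, −78 to 0 °C; neutral alumina filtration
Reagents that add atoms: none
Why: This is the ynol ether synthesis from 1,2-dichlorovinyl ethers (deprotonation, loss of chloride to 11, chlorine–lithium exchange to 12), followed by the standard C-acylation of a lithium acetylide by a chloroformate.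

Step 7
Reactants: 14 (E)-pent-3-en-2-one
Product: 16 (E)-2-(tert-butyldimethylsilyloxy)penta-1,3-diene, via lithium dienolate 15 (not isolated)
Conditions: LiN(i-Pr)2, THF, −78 °C; TBSOTf, −78 to 0 °C; pentane/aq. NaHCO3 work-up, distillation
Reagents that add atoms: tert-butyldimethylsilyl trifluoromethanesulfonate CC(C)(C)[Si](C)(C)OS(=O)(=O)C(F)(F)F
Why: Kinetic deprotonation of the enone at the methyl ketone carbon gives the cross-conjugated enolate, and O-silylation gives the 2-silyloxydiene with the E double bond untouched.

Step 8
Reactants: 13 methyl 3-[2-(benzyloxy)-4-methoxy-6-pentylphenoxy]prop-2-ynoate, 16 (E)-2-(tert-butyldimethylsilyloxy)penta-1,3-diene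
Product: 17 methyl (6RS)-2-[2-(benzyloxy)-4-methoxy-6-pentylphenoxy]-4-(tert-butyldimethylsilyloxy)-6-methylcyclohexa-1,4-diene-1-carboxylate (racemic)
Conditions: 16 (4 equiv), BHT (5 mol%), toluene, sealed tube, 150 °C; evaporation, filtration through Et3N-deactivated silica
Reagents that add atoms: none
Why: Proposed new method: the step is a thermal normal-electron-demand [4+2] cycloaddition in which the HOMO of silyloxydiene 16 combines with the LUMO of the ester-activated alkyne 13, and the closest known reaction type is the Diels–Alder reaction of 2-silyloxy-1,3-dienes with propiolates or acetylenedicarboxylates followed by dehydrogenation to phenol derivatives, which has not been shown for a β-aryloxy (push–pull) alkynoate. Ring A closes as a six-membered carbocycle by suprafacial addition across the diene termini, bonds C7–C8 and C4a–C8a forming in the same event, although asynchronously with C7–C8 leading (at the polar limit a Mukaiyama–Michael addition followed by ring closure, which gives the same adduct). The one new stereocentre, C4a (C6 of the cyclohexadiene), has no controlling element because an alkyne dienophile has no endo/exo distinction and no chiral group is present, so 17 should form as a racemate and the centre is flattened in step 9. The selectivity needed is regiochemical, and both diene substituents secure it: the 2-silyloxy group and the 4-methyl group each place the largest HOMO coefficient on the CH2 terminus, which bonds to the ester β-carbon C8, so that the ester ends up para to O6 and ortho to the methyl group. The dienophile is built to survive the heating: an aryl ynol ether has no β-hydrogen on its oxygen substituent for retro-ene loss, the twisted di-ortho-substituted aryloxy group donates less than an alkoxy group, and in the adduct the aryloxy group sits on an sp2 carbon of a vinylogous carbonate and cannot be eliminated.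

Step 9
Reactants: 17 methyl (6RS)-2-[2-(benzyloxy)-4-methoxy-6-pentylphenoxy]-4-(tert-butyldimethylsilyloxy)-6-methylcyclohexa-1,4-diene-1-carboxylate
Product: 18 methyl 2-[2-(benzyloxy)-4-methoxy-6-pentylphenoxy]-4-(tert-butyldimethylsilyloxy)-6-methylbenzoate
Conditions: DDQ (1.1 equiv), toluene, rt
Reagents that add atoms: none
Why: DDQ dehydrogenation of a cyclohexa-1,4-diene (hydride abstraction from a doubly allylic ring C–H, then proton loss) is driven by aromatisation, turns the silyl enol ether into an aryl silyl ether and removes the stereocentre.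

Step 10
Reactants: 18 methyl 2-[2-(benzyloxy)-4-methoxy-6-pentylphenoxy]-4-(tert-butyldimethylsilyloxy)-6-methylbenzoate
Product: 19 methyl 4-(benzyloxy)-2-[2-(benzyloxy)-4-methoxy-6-pentylphenoxy]-6-methylbenzoate
Conditions: CsF, BnBr, DMF, rt
Reagents that add atoms: benzyl bromide BrCc1ccccc1
Why: Fluoride cleaves the aryl silyl ether to the caesium phenoxide, which undergoes Williamson benzylation in the same flask, so that O6 carries the same base-stable group as O2'.

Step 11
Reactants: 20 hexanoyl chloride, 21 N,O-dimethylhydroxylamine hydrochloride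
Product: 22 N-methoxy-N-methylhexanamide
Conditions: K2CO3, H2O/CH2Cl2, 0 °C to rt
Reagents that add atoms: none
Why: Schotten–Baumann acylation of the amine liberated from its hydrochloride gives the N-methoxy-N-methylamide.

Step 12
Reactants: 19 methyl 4-(benzyloxy)-2-[2-(benzyloxy)-4-methoxy-6-pentylphenoxy]-6-methylbenzoate, 22 N-methoxy-N-methylhexanamide
Product: 25 methyl 4-(benzyloxy)-2-[2-(benzyloxy)-4-methoxy-6-pentylphenoxy]-6-(2-oxoheptyl)benzoate, via benzylic lithium compound 23 (not isolated), via tetrahedral lithium alkoxide 24 (not isolated)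
Conditions: LiN(i-Pr)2, THF, −78 °C; then 22, −78 to −20 °C; cold dilute aq. HCl
Reagents that add atoms: none
Why: Lateral (benzylic) lithiation of an ortho-toluate whose ester is shielded by two ortho substituents gives anion 23, and its addition to the N-methoxy-N-methylamide stops at the chelated adduct 24 (Weinreb ketone synthesis), which releases the ketone only on acidic quench.

Step 13
Reactants: 25 methyl 4-(benzyloxy)-2-[2-(benzyloxy)-4-methoxy-6-pentylphenoxy]-6-(2-oxoheptyl)benzoate
Product: 26 6-(benzyloxy)-8-[2-(benzyloxy)-4-methoxy-6-pentylphenoxy]-3-pentyl-1H-isochromen-1-one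
Conditions: p-TsOH·H2O (0.2 equiv), toluene, 4 Å molecular sieves, 90 °C
Reagents that add atoms: none
Why: In this acid-catalysed enol lactonisation the enol oxygen of the benzyl ketone attacks the neighbouring ester in a 6-exo-trig transesterification and methanol is lost, whereas base would favour Claisen-type C-cyclisation to a naphthol.

Step 14
Reactants: 26 6-(benzyloxy)-8-[2-(benzyloxy)-4-methoxy-6-pentylphenoxy]-3-pentyl-1H-isochromen-1-one
Product: 27 6-hydroxy-8-(2-hydroxy-4-methoxy-6-pentylphenoxy)-3-pentyl-1H-isochromen-1-one (NP-007099)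
Conditions: H2 (1 atm), Pd/C (10 wt% palladium on carbon), EtOAc, rt, stopped after uptake of 2 equiv
Reagents that add atoms: none
Why: Catalytic hydrogenolysis should remove both aryl benzyl ethers, while the conjugated trisubstituted C3=C4 bond of the enol lactone is expected to react far more slowly and the methyl and diaryl ethers are inert.

**Compound list**

1 | olivetol (5-pentylbenzene-1,3-diol) | CCCCCc1cc(O)cc(O)c1 | starting material
2 | [(2,4-dihydroxy-6-pentylphenyl)methylidene]dimethyliminium dichlorophosphate | CCCCCc1cc(O)cc(O)c1C=[N+](C)C.[O-]P(=O)(Cl)Cl | intermediate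
3 | 2,4-dihydroxy-6-pentylbenzaldehyde | CCCCCc1cc(O)cc(O)c1C=O | intermediate
4 | 2-hydroxy-4-methoxy-6-pentylbenzaldehyde | CCCCCc1cc(OC)cc(O)c1C=O | intermediate
5 | 2-(benzyloxy)-4-methoxy-6-pentylbenzaldehyde | CCCCCc1cc(OC)cc(OCc2ccccc2)c1C=O | intermediate
6 | 2-(benzyloxy)-4-methoxy-6-pentylphenyl formate | O=COc1c(OCc2ccccc2)cc(OC)cc1CCCCC | intermediate
7 | 2-(benzyloxy)-4-methoxy-6-pentylphenol | CCCCCc1cc(OC)cc(OCc2ccccc2)c1O | intermediate
8 | trichloroethylene | ClC=C(Cl)Cl | starting material
9 | 1-(benzyloxy)-2-{[(E)-1,2-dichloroethenyl]oxy}-5-methoxy-3-pentylbenzene | Cl/C=C(/Cl)Oc1c(OCc2ccccc2)cc(OC)cc1CCCCC | intermediate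
10 | methyl chloroformate | COC(=O)Cl | starting material
11 | 1-(benzyloxy)-2-[(chloroethynyl)oxy]-5-methoxy-3-pentylbenzene | ClC#COc1c(OCc2ccccc2)cc(OC)cc1CCCCC | intermediate
12 | lithium [2-(benzyloxy)-4-methoxy-6-pentylphenoxy]acetylide | [Li]C#COc1c(OCc2ccccc2)cc(OC)cc1CCCCC | intermediate
13 | methyl 3-[2-(benzyloxy)-4-methoxy-6-pentylphenoxy]prop-2-ynoate | COC(=O)C#COc1c(OCc2ccccc2)cc(OC)cc1CCCCC | intermediate
14 | (E)-pent-3-en-2-one | C/C=C/C(C)=O | starting material
15 | lithium (3E)-penta-1,3-dien-2-olate | [Li]OC(=C)/C=C/C | intermediate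
16 | (E)-2-(tert-butyldimethylsilyloxy)penta-1,3-diene | C/C=C/C(=C)O[Si](C)(C)C(C)(C)C | intermediate
17 | methyl (6RS)-2-[2-(benzyloxy)-4-methoxy-6-pentylphenoxy]-4-(tert-butyldimethylsilyloxy)-6-methylcyclohexa-1,4-diene-1-carboxylate (racemic, one enantiomer drawn) | COC(=O)C1=C(Oc2c(OCc3ccccc3)cc(OC)cc2CCCCC)CC(O[Si](C)(C)C(C)(C)C)=C[C@H]1C | intermediate
18 | methyl 2-[2-(benzyloxy)-4-methoxy-6-pentylphenoxy]-4-(tert-butyldimethylsilyloxy)-6-methylbenzoate | COC(=O)c1c(C)cc(O[Si](C)(C)C(C)(C)C)cc1Oc1c(OCc2ccccc2)cc(OC)cc1CCCCC | intermediate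
19 | methyl 4-(benzyloxy)-2-[2-(benzyloxy)-4-methoxy-6-pentylphenoxy]-6-methylbenzoate | COC(=O)c1c(C)cc(OCc2ccccc2)cc1Oc1c(OCc2ccccc2)cc(OC)cc1CCCCC | intermediate
20 | hexanoyl chloride | CCCCCC(=O)Cl | starting material
21 | N,O-dimethylhydroxylamine hydrochloride | CNOC.Cl | starting material
22 | N-methoxy-N-methylhexanamide | CCCCCC(=O)N(C)OC | intermediate
23 | methyl 4-(benzyloxy)-2-[2-(benzyloxy)-4-methoxy-6-pentylphenoxy]-6-(lithiomethyl)benzoate | COC(=O)c1c(C[Li])cc(OCc2ccccc2)cc1Oc1c(OCc2ccccc2)cc(OC)cc1CCCCC | intermediate
24 | lithium alkoxide adduct of 23 and 22 (racemic hemiaminal centre, not specified) | COC(=O)c1c(CC(O[Li])(CCCCC)N(C)OC)cc(OCc2ccccc2)cc1Oc1c(OCc2ccccc2)cc(OC)cc1CCCCC | intermediate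
25 | methyl 4-(benzyloxy)-2-[2-(benzyloxy)-4-methoxy-6-pentylphenoxy]-6-(2-oxoheptyl)benzoate | COC(=O)c1c(CC(=O)CCCCC)cc(OCc2ccccc2)cc1Oc1c(OCc2ccccc2)cc(OC)cc1CCCCC | intermediate
26 | 6-(benzyloxy)-8-[2-(benzyloxy)-4-methoxy-6-pentylphenoxy]-3-pentyl-1H-isochromen-1-one | CCCCCc1cc2cc(OCc3ccccc3)cc(Oc3c(OCc4ccccc4)cc(OC)cc3CCCCC)c2c(=O)o1 | intermediate
27 | 6-hydroxy-8-(2-hydroxy-4-methoxy-6-pentylphenoxy)-3-pentyl-1H-isochromen-1-one (NP-007099) | CCCCCc1cc2cc(O)cc(Oc3c(O)cc(OC)cc3CCCCC)c2c(=O)o1 | target

**Step count and risks**

Total: 14 steps. Longest linear sequence: 12 steps (steps 1–6, 8–10 and 12–14); steps 7 and 11 are one-step side branches.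

Steps most likely to fail:

1. Step 8 (bears the new-method label). The alkyne, deactivated by donation from the aryloxy oxygen, may not engage the diene before the diene oligomerises or loses its silyl group, or the addition may stop at an open-chain Michael adduct. The fallback uses known chemistry, gives up the ring-forming step and takes ring A from the aromatic pool; it sets out from phenol 7 and returns to the route at 19. Commercial methyl orsellinate (methyl 2,4-dihydroxy-6-methylbenzoate) would be benzylated at its non-chelated 4-hydroxyl (BnBr, K2CO3, acetone) to give methyl 4-(benzyloxy)-2-hydroxy-6-methylbenzoate F1. Triflation (Tf2O, pyridine, CH2Cl2, 0 °C) would give methyl 4-(benzyloxy)-2-methyl-6-(trifluoromethylsulfonyloxy)benzoate F2. Palladium-catalysed diaryl ether coupling of F2 with 7 (Pd(OAc)2, 2-di-tert-butylphosphino-2',4',6'-triisopropylbiphenyl, K3PO4, toluene, 100 °C, slow addition of F2) would then give 19, and the route continues with step 12.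

2. Step 6. Acetylide 12 may add a second time to the ester or to the electrophilic alkyne carbon of the product, excess n-BuLi may metalate ring B or a benzylic position, and the push–pull alkyne may hydrate during isolation. The fallback separates alkyne formation from ester formation and replaces the acylating electrophile by a catalytic carboxylation; it sets out from 9 and returns at 13. Treatment of 9 with n-BuLi (2.2 equiv, THF, −78 °C) and a methanol quench would give the isolable terminal ynol ether 1-(benzyloxy)-2-(ethynyloxy)-5-methoxy-3-pentylbenzene F3. Carboxylation under AgI catalysis (Cs2CO3, CO2 at 1 atm, DMF, 50 °C) would give caesium 3-[2-(benzyloxy)-4-methoxy-6-pentylphenoxy]prop-2-ynoate F4, a carboxylate that cannot be attacked further, and MeI added to the same flask would give 13.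

3. Step 14. Hydrogen may add to the C3=C4 double bond of the isocoumarin before both benzyl groups are gone, giving over-reduction to the 3,4-dihydroisocoumarin. The fallback replaces hydrogenolysis by Lewis-acid cleavage; it sets out from 26 and returns at 27. BCl3 with pentamethylbenzene as cation scavenger (CH2Cl2, −78 °C) should remove aryl benzyl ethers without touching the aryl methyl ether, the lactone or the double bond. No compound outside the list is made on this path (line F0 below).

**Further compounds**

F1 | step 8 | methyl 4-(benzyloxy)-2-hydroxy-6-methylbenzoate | COC(=O)c1c(C)cc(OCc2ccccc2)cc1O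
F2 | step 8 | methyl 4-(benzyloxy)-2-methyl-6-(trifluoromethylsulfonyloxy)benzoate | COC(=O)c1c(C)cc(OCc2ccccc2)cc1OS(=O)(=O)C(F)(F)F
F3 | step 6 | 1-(benzyloxy)-2-(ethynyloxy)-5-methoxy-3-pentylbenzene | C#COc1c(OCc2ccccc2)cc(OC)cc1CCCCC
F4 | step 6 | caesium 3-[2-(benzyloxy)-4-methoxy-6-pentylphenoxy]prop-2-ynoate | [Cs+].[O-]C(=O)C#COc1c(OCc2ccccc2)cc(OC)cc1CCCCC
F0 | step 14 | none | none
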